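The route rests on disconnecting the C2–C3 bond of the dihydrofuran ring (ring B). Because C2 is a methine held between O1 and the 3,4-dimethoxyphenyl ring (ring C), it can be traced back to the benzylic methylene of an aryl 3,4-dimethoxybenzyl ether, with C3 as a carbene carbon. A single chiral dirhodium-catalysed intramolecular C–H insertion then forges C2–C3, closes ring B and sets both stereocentres (C2 absolutely; C3 cis, later epimerised to trans). The precursor is a methyl aryldiazoacetate whose benzene ring (ring A) carries the ortho 3,4-dimethoxybenzyloxy group, a neighbouring silyloxy group (the future 7-OH) and a para bromide (the future acrylic acid site).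

Key step: step 8

Assumption (remark on the chemistry): Rh2(S-PTTL)4 is taken to deliver the 2R configuration, by analogy with simpler 2-(benzyloxy)aryl diazoacetates. If the opposite sense were found, the mirror-image catalyst Rh2(R-PTTL)4 would be used with nothing else changed.

Abbreviations: TIPS = triisopropylsilyl; DIAD = diisopropyl azodicarboxylate; p-ABSA = 4-acetamidobenzenesulfonyl azide; DBU = 1,8-diazabicyclo[5.4.0]undec-7-ene; TBAF = tetrabutylammonium fluoride.

Step 1
Reactants: 1 5-bromo-2-hydroxy-3-methoxybenzaldehyde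
Product: 2 5-bromo-2,3-dihydroxybenzaldehyde
Conditions: BBr3, CH2Cl2, −78 °C to rt; then H2O
Reagents that add atoms: none
Why: Lewis-acid O-demethylation, in which bromide attacks the methyl group of the boron-complexed ether, is assisted by the neighbouring hydroxyl and should leave the formyl group and the aryl bromide untouched, so the bromine position is fixed by the starting material.

Step 2
Reactants: 2 5-bromo-2,3-dihydroxybenzaldehyde
Product: 3 5-bromo-2-hydroxy-3-(triisopropylsilyloxy)benzaldehyde
Conditions: TIPSCl (1.05 equiv), imidazole, DMF, 0 °C to rt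
Reagents that add atoms: chlorotriisopropylsilane, CC(C)[Si](Cl)(C(C)C)C(C)C
Why: Regioselective O-silylation should occur at the 3-OH, which is less hindered and not tied up in the hydrogen bond to the formyl group, and any 2-O-silyl isomer should relax by O-to-O silyl shift to this same, thermodynamically preferred chelated isomer.

Step 3
Reactants: 3 5-bromo-2-hydroxy-3-(triisopropylsilyloxy)benzaldehyde; 4 3,4-dimethoxybenzyl alcohol
Product: 5 5-bromo-2-(3,4-dimethoxybenzyloxy)-3-(triisopropylsilyloxy)benzaldehyde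
Conditions: PPh3, DIAD, THF, 0 °C to rt
Reagents that add atoms: none
Why: Mitsunobu etherification of the acidic, formyl-conjugated phenol with a primary benzylic alcohol forms the aryl ether without a long-lived free phenoxide in a dipolar medium, so the silyl group should stay on O3.

Step 4
Reactants: 5 5-bromo-2-(3,4-dimethoxybenzyloxy)-3-(triisopropylsilyloxy)benzaldehyde
Product: 6 [5-bromo-2-(3,4-dimethoxybenzyloxy)-3-(2-methoxyethenyl)phenoxy]triisopropylsilane (E/Z mixture)
Conditions: MeOCH2PPh3Cl, NaN(SiMe3)2, THF, 0 °C; then 5, 0 °C to rt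
Reagents that add atoms: (methoxymethyl)triphenylphosphonium chloride, [Cl-].COC[P+](c1ccccc1)(c1ccccc1)c1ccccc1
Why: Wittig methoxymethylenation of a non-enolisable aryl aldehyde adds the one carbon that later becomes the C3 substituent, and the alkene geometry is irrelevant because both isomers hydrolyse to the same aldehyde.

Step 5
Reactants: 6 [5-bromo-2-(3,4-dimethoxybenzyloxy)-3-(2-methoxyethenyl)phenoxy]triisopropylsilane
Product: 8 2-[5-bromo-2-(3,4-dimethoxybenzyloxy)-3-(triisopropylsilyloxy)phenyl]acetic acid, via arylacetaldehyde 7 (not isolated)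
Conditions: 1 M HCl, THF, rt; then Na2HPO4 to pH 4, t-BuOH, 2-methyl-2-butene, NaClO2, 0 °C to rt
Reagents that add atoms: water, O; sodium chlorite, [Na+].[O-]Cl=O
Why: Acid-catalysed enol ether hydrolysis (C-protonation, hydration of the oxocarbenium ion, loss of methanol) followed in the same flask by Pinnick oxidation should convert the sensitive arylacetaldehyde to the acid before it can condense, with 2-methyl-2-butene scavenging hypochlorous acid to protect the electron-rich ring C.

Step 6
Reactants: 8 2-[5-bromo-2-(3,4-dimethoxybenzyloxy)-3-(triisopropylsilyloxy)phenyl]acetic acid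
Product: 9 methyl 2-[5-bromo-2-(3,4-dimethoxybenzyloxy)-3-(triisopropylsilyloxy)phenyl]acetate
Conditions: MeI, KHCO3, DMF, rt
Reagents that add atoms: iodomethane, CI
Why: SN2 O-alkylation of the carboxylate gives the methyl ester under conditions too weakly basic to deprotonate the benzylic methylene or cleave the aryl silyl ether.

Step 7
Reactants: 9 methyl 2-[5-bromo-2-(3,4-dimethoxybenzyloxy)-3-(triisopropylsilyloxy)phenyl]acetate
Product: 10 methyl 2-[5-bromo-2-(3,4-dimethoxybenzyloxy)-3-(triisopropylsilyloxy)phenyl]-2-diazoacetate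
Conditions: p-ABSA, DBU, MeCN, 0 °C to rt
Reagents that add atoms: 4-acetamidobenzenesulfonyl azide, CC(=O)Nc1ccc(cc1)S(=O)(=O)N=[N+]=[N-]
Why: Regitz diazo transfer, in which the DBU-generated arylacetate enolate attacks the terminal azide nitrogen and the triazene collapses to the diazo ester and the sulfonamide, is standard for methyl arylacetates and non-nucleophilic DBU spares the silyl ether.

Step 8
Reactants: 10 methyl 2-[5-bromo-2-(3,4-dimethoxybenzyloxy)-3-(triisopropylsilyloxy)phenyl]-2-diazoacetate
Product: 11 methyl (2R,3S)-5-bromo-2-(3,4-dimethoxyphenyl)-7-(triisopropylsilyloxy)-2,3-dihydro-1-benzofuran-3-carboxylate (cis)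
Conditions: Rh2(S-PTTL)4 (dirhodium tetrakis[N-phthaloyl-(S)-tert-leucinate], 1 mol %), toluene, −60 °C, slow addition of 10
Reagents that add atoms: none
Why: Rh2(S-PTTL)4 expels N2 from 10 to give an electrophilic donor/acceptor rhodium carbene at the future C3, which takes up one hydridic C–H bond of the O1–CH2–aryl methylene in a concerted, asynchronous three-centre event that makes the C2–C3 bond and releases the catalyst (the bond broken is C–H; the O1–CH2 bond stays intact). The closest known reaction type is the chiral dirhodium tetracarboxylate-catalysed intramolecular C–H insertion of 2-(benzyloxy)aryl diazoacetates to cis-2-aryl-2,3-dihydrobenzofuran-3-carboxylates. Ring B (O1–C2–C3–C3a–C7a) closes as a 1,5-insertion through a five-membered cyclic transition state. C2 is set by the chiral phthalimido carboxylate ligands, which discriminate the two enantiotopic methylene hydrogens (S-ligand taken to give 2R), and C3 forms cis to the aryl group under kinetic control because aryl and ester both point away from the rhodium face in the compact insertion transition state. The step needs chemoselectivity for this C–H bond over Büchner addition to ring C, ylide formation at O1 and carbene dimerisation, which the double activation of the C–H bond (alpha to oxygen and benzylic to an electron-rich arene), the ortho tether, the flanking silyloxy group that turns the OCH2 group toward the carbene, low temperature and slow addition should secure, while bromide, silyl ether and methyl ethers are inert.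

Step 9
Reactants: 11 methyl (2R,3S)-5-bromo-2-(3,4-dimethoxyphenyl)-7-(triisopropylsilyloxy)-2,3-dihydro-1-benzofuran-3-carboxylate
Product: 12 methyl (2R,3R)-5-bromo-2-(3,4-dimethoxyphenyl)-7-(triisopropylsilyloxy)-2,3-dihydro-1-benzofuran-3-carboxylate (trans)
Conditions: DBU, MeCN, rt to 40 °C
Reagents that add atoms: none
Why: Base-mediated epimerisation through the benzylic ester enolate inverts only C3 and should settle on the trans isomer, which relieves the eclipsing of aryl and ester groups, while C2 is untouched and non-nucleophilic DBU spares the ester and the aryl silyl ether.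

Step 10
Reactants: 12 methyl (2R,3R)-5-bromo-2-(3,4-dimethoxyphenyl)-7-(triisopropylsilyloxy)-2,3-dihydro-1-benzofuran-3-carboxylate
Product: 13 [(2R,3S)-5-bromo-2-(3,4-dimethoxyphenyl)-7-(triisopropylsilyloxy)-2,3-dihydro-1-benzofuran-3-yl]methanol (trans)
Conditions: LiBH4, THF, 0 °C to rt
Reagents that add atoms: none
Why: Chemoselective borohydride reduction of the ester to the primary alcohol leaves the aryl bromide and silyl ether intact and does not touch either stereocentre (the descriptor at C3 changes to S only through the priority rules).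

Step 11
Reactants: 13 [(2R,3S)-5-bromo-2-(3,4-dimethoxyphenyl)-7-(triisopropylsilyloxy)-2,3-dihydro-1-benzofuran-3-yl]methanol; 14 methyl acrylate
Product: 15 methyl (E)-3-[(2R,3S)-2-(3,4-dimethoxyphenyl)-3-(hydroxymethyl)-7-(triisopropylsilyloxy)-2,3-dihydro-1-benzofuran-5-yl]prop-2-enoate
Conditions: Pd(OAc)2 (5 mol %), P(o-tol)3 (12 mol %), Et3N, DMF, 100 °C
Reagents that add atoms: none
Why: Mizoroki–Heck coupling (oxidative addition of the aryl bromide to zerovalent palladium formed in situ, syn-carbopalladation of the acrylate, syn-beta-hydride elimination) should give the E-cinnamate and tolerates the free primary alcohol.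

Step 12
Reactants: 15 methyl (E)-3-[(2R,3S)-2-(3,4-dimethoxyphenyl)-3-(hydroxymethyl)-7-(triisopropylsilyloxy)-2,3-dihydro-1-benzofuran-5-yl]prop-2-enoate
Product: 17 (E)-3-[(2R,3S)-2-(3,4-dimethoxyphenyl)-7-hydroxy-3-(hydroxymethyl)-2,3-dihydro-1-benzofuran-5-yl]prop-2-enoic acid (target), via phenolic methyl ester 16 (not isolated)
Conditions: TBAF, THF, 0 °C; then LiOH, H2O/MeOH, rt; then 1 M HCl to pH 3
Reagents that add atoms: lithium hydroxide, [Li+].[OH-]
Why: Fluoride cleaves the aryl Si–O bond and hydroxide then saponifies the cinnamate by acyl substitution in the same flask, and neither stereocentre carries an acidifying group any longer, so the trans (2R,3S) configuration should be retained.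

Compound list
1 | 5-bromo-2-hydroxy-3-methoxybenzaldehyde | O=Cc1cc(Br)cc(OC)c1O | starting material
2 | 5-bromo-2,3-dihydroxybenzaldehyde | O=Cc1cc(Br)cc(O)c1O | intermediate
3 | 5-bromo-2-hydroxy-3-(triisopropylsilyloxy)benzaldehyde | O=Cc1cc(Br)cc(O[Si](C(C)C)(C(C)C)C(C)C)c1O | intermediate
4 | 3,4-dimethoxybenzyl alcohol | COc1ccc(CO)cc1OC | starting material
5 | 5-bromo-2-(3,4-dimethoxybenzyloxy)-3-(triisopropylsilyloxy)benzaldehyde | O=Cc1cc(Br)cc(O[Si](C(C)C)(C(C)C)C(C)C)c1OCc1ccc(OC)c(OC)c1 | intermediate
6 | [5-bromo-2-(3,4-dimethoxybenzyloxy)-3-(2-methoxyethenyl)phenoxy]triisopropylsilane (E/Z mixture) | COC=Cc1cc(Br)cc(O[Si](C(C)C)(C(C)C)C(C)C)c1OCc1ccc(OC)c(OC)c1 | intermediate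
7 | 2-[5-bromo-2-(3,4-dimethoxybenzyloxy)-3-(triisopropylsilyloxy)phenyl]acetaldehyde | O=CCc1cc(Br)cc(O[Si](C(C)C)(C(C)C)C(C)C)c1OCc1ccc(OC)c(OC)c1 | intermediate
8 | 2-[5-bromo-2-(3,4-dimethoxybenzyloxy)-3-(triisopropylsilyloxy)phenyl]acetic acid | OC(=O)Cc1cc(Br)cc(O[Si](C(C)C)(C(C)C)C(C)C)c1OCc1ccc(OC)c(OC)c1 | intermediate
9 | methyl 2-[5-bromo-2-(3,4-dimethoxybenzyloxy)-3-(triisopropylsilyloxy)phenyl]acetate | COC(=O)Cc1cc(Br)cc(O[Si](C(C)C)(C(C)C)C(C)C)c1OCc1ccc(OC)c(OC)c1 | intermediate
10 | methyl 2-[5-bromo-2-(3,4-dimethoxybenzyloxy)-3-(triisopropylsilyloxy)phenyl]-2-diazoacetate | COc1ccc(COc2c(O[Si](C(C)C)(C(C)C)C(C)C)cc(Br)cc2C(=[N+]=[N-])C(=O)OC)cc1OC | intermediate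
11 | methyl (2R,3S)-5-bromo-2-(3,4-dimethoxyphenyl)-7-(triisopropylsilyloxy)-2,3-dihydro-1-benzofuran-3-carboxylate (cis) | COc1ccc([C@@H]2Oc3c(O[Si](C(C)C)(C(C)C)C(C)C)cc(Br)cc3[C@@H]2C(=O)OC)cc1OC | intermediate
12 | methyl (2R,3R)-5-bromo-2-(3,4-dimethoxyphenyl)-7-(triisopropylsilyloxy)-2,3-dihydro-1-benzofuran-3-carboxylate (trans) | COc1ccc([C@@H]2Oc3c(O[Si](C(C)C)(C(C)C)C(C)C)cc(Br)cc3[C@H]2C(=O)OC)cc1OC | intermediate
13 | [(2R,3S)-5-bromo-2-(3,4-dimethoxyphenyl)-7-(triisopropylsilyloxy)-2,3-dihydro-1-benzofuran-3-yl]methanol (trans) | COc1ccc([C@@H]2Oc3c(O[Si](C(C)C)(C(C)C)C(C)C)cc(Br)cc3[C@H]2CO)cc1OC | intermediate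
14 | methyl acrylate | C=CC(=O)OC | starting material
15 | methyl (E)-3-[(2R,3S)-2-(3,4-dimethoxyphenyl)-3-(hydroxymethyl)-7-(triisopropylsilyloxy)-2,3-dihydro-1-benzofuran-5-yl]prop-2-enoate | COc1ccc([C@@H]2Oc3c(O[Si](C(C)C)(C(C)C)C(C)C)cc(/C=C/C(=O)OC)cc3[C@H]2CO)cc1OC | intermediate
16 | methyl (E)-3-[(2R,3S)-2-(3,4-dimethoxyphenyl)-7-hydroxy-3-(hydroxymethyl)-2,3-dihydro-1-benzofuran-5-yl]prop-2-enoate | COc1ccc([C@@H]2Oc3c(O)cc(/C=C/C(=O)OC)cc3[C@H]2CO)cc1OC | intermediate
17 | (E)-3-[(2R,3S)-2-(3,4-dimethoxyphenyl)-7-hydroxy-3-(hydroxymethyl)-2,3-dihydro-1-benzofuran-5-yl]prop-2-enoic acid | COc1ccc([C@@H]2Oc3c(O)cc(/C=C/C(=O)O)cc3[C@H]2CO)cc1OC | target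

Total step count: 12. Longest linear sequence: 12 steps (1 to 17).

Steps most likely to fail

1. Step 8 (key step). The catalyst may fail to discriminate the two enantiotopic methylene hydrogens, or show the opposite sense, with this more hindered and more electron-rich ether. The insertion may also turn stepwise (hydride transfer to a benzylic oxocarbenium zwitterion), which would erode both the enantiomeric purity and the cis preference. The carbene may be diverted into Büchner addition on ring C or into dimerisation. Fallback, from 8 back to 13: acid 8 would be esterified (EDC·HCl, DMAP, CH2Cl2) with (R)-2-hydroxy-1-(pyrrolidin-1-yl)propan-1-one to give (R)-1-oxo-1-(pyrrolidin-1-yl)propan-2-yl 2-[5-bromo-2-(3,4-dimethoxybenzyloxy)-3-(triisopropylsilyloxy)phenyl]acetate F1. Diazo transfer (p-ABSA, DBU, MeCN) would give (R)-1-oxo-1-(pyrrolidin-1-yl)propan-2-yl 2-[5-bromo-2-(3,4-dimethoxybenzyloxy)-3-(triisopropylsilyloxy)phenyl]-2-diazoacetate F2. Insertion with Rh2(DOSP)4 (dirhodium tetrakis[N-(4-dodecylbenzenesulfonyl)prolinate]) of the appropriate handedness in CH2Cl2 should then give (R)-1-oxo-1-(pyrrolidin-1-yl)propan-2-yl (2R,3R)-5-bromo-2-(3,4-dimethoxyphenyl)-7-(triisopropylsilyloxy)-2,3-dihydro-1-benzofuran-3-carboxylate F3 directly as the trans isomer. The pairing of the R auxiliary with the matched catalyst enantiomer is taken to give 2R, and the covalently bound auxiliary makes any stereochemical leakage a separable diastereomer. LiBH4 in THF would reduce F3 to alcohol 13 and release the auxiliary alcohol, bypassing 9 to 12.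

2. Step 3. The silyl group may shift from O3 to O2 in the transient phenoxide, or etherification of the doubly ortho-flanked phenol may be slow enough for desilylation to compete, giving regioisomeric or unsilylated ethers. Fallback, from 2 back to 5: the dianion of 2 (NaH, 2.2 equiv, DMSO) would be alkylated with allyl bromide (1.0 equiv) at the more nucleophilic, non-chelated O3 to give 3-(allyloxy)-5-bromo-2-hydroxybenzaldehyde F4. Alkylation with 3,4-dimethoxybenzyl chloride (K2CO3, NaI, DMF), with no migratory group present, would give 3-(allyloxy)-5-bromo-2-(3,4-dimethoxybenzyloxy)benzaldehyde F5. Deallylation with Pd(PPh3)4 (tetrakis(triphenylphosphine)palladium, zerovalent palladium) and morpholine in THF at rt would give 5-bromo-2-(3,4-dimethoxybenzyloxy)-3-hydroxybenzaldehyde F6. Silylation (TIPSCl, imidazole, DMF), now next to an alkyl ether, returns to 5.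

3. Step 5. Acid may ionise the 3,4-dimethoxybenzyl aryl ether during enol ether hydrolysis, and the arylacetaldehyde may self-condense or air-oxidise before it is oxidised. Fallback, from 5 back to 8, with no acid and no free aldehyde: methylenation of 5 (MePPh3Br, KN(SiMe3)2, THF) would give [5-bromo-2-(3,4-dimethoxybenzyloxy)-3-ethenylphenoxy]triisopropylsilane F7. Anti-Markovnikov hydroboration with 9-BBN and oxidation with NaBO3·4H2O would give 2-[5-bromo-2-(3,4-dimethoxybenzyloxy)-3-(triisopropylsilyloxy)phenyl]ethanol F8. Oxidation with catalytic TEMPO and PhI(OAc)2 in MeCN/water would take F8 to acid 8.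

Further compounds
F1 | step 8 | (R)-1-oxo-1-(pyrrolidin-1-yl)propan-2-yl 2-[5-bromo-2-(3,4-dimethoxybenzyloxy)-3-(triisopropylsilyloxy)phenyl]acetate | C[C@@H](OC(=O)Cc1cc(Br)cc(O[Si](C(C)C)(C(C)C)C(C)C)c1OCc1ccc(OC)c(OC)c1)C(=O)N1CCCC1
F2 | step 8 | (R)-1-oxo-1-(pyrrolidin-1-yl)propan-2-yl 2-[5-bromo-2-(3,4-dimethoxybenzyloxy)-3-(triisopropylsilyloxy)phenyl]-2-diazoacetate | C[C@@H](OC(=O)C(=[N+]=[N-])c1cc(Br)cc(O[Si](C(C)C)(C(C)C)C(C)C)c1OCc1ccc(OC)c(OC)c1)C(=O)N1CCCC1
F3 | step 8 | (R)-1-oxo-1-(pyrrolidin-1-yl)propan-2-yl (2R,3R)-5-bromo-2-(3,4-dimethoxyphenyl)-7-(triisopropylsilyloxy)-2,3-dihydro-1-benzofuran-3-carboxylate | COc1ccc([C@@H]2Oc3c(O[Si](C(C)C)(C(C)C)C(C)C)cc(Br)cc3[C@H]2C(=O)O[C@H](C)C(=O)N4CCCC4)cc1OC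
F4 | step 3 | 3-(allyloxy)-5-bromo-2-hydroxybenzaldehyde | O=Cc1cc(Br)cc(OCC=C)c1O
F5 | step 3 | 3-(allyloxy)-5-bromo-2-(3,4-dimethoxybenzyloxy)benzaldehyde | O=Cc1cc(Br)cc(OCC=C)c1OCc1ccc(OC)c(OC)c1
F6 | step 3 | 5-bromo-2-(3,4-dimethoxybenzyloxy)-3-hydroxybenzaldehyde | O=Cc1cc(Br)cc(O)c1OCc1ccc(OC)c(OC)c1
F7 | step 5 | [5-bromo-2-(3,4-dimethoxybenzyloxy)-3-ethenylphenoxy]triisopropylsilane | C=Cc1cc(Br)cc(O[Si](C(C)C)(C(C)C)C(C)C)c1OCc1ccc(OC)c(OC)c1
F8 | step 5 | 2-[5-bromo-2-(3,4-dimethoxybenzyloxy)-3-(triisopropylsilyloxy)phenyl]ethanol | OCCc1cc(Br)cc(O[Si](C(C)C)(C(C)C)C(C)C)c1OCc1ccc(OC)c(OC)c1
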